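One mM of X is the unit we count in. The runs so far lose 9.78 mM of E in the east flask by 20.0 h and 10.0 mM in the north-east flask by 30.0 h, against [X] = 10 mM charged in each. So we take X as the limiting reagent, spent one to one with E.

| setting | east | north-east | flask |
|---|---|---|---|
| E | 20 mM | 20 mM | 20 mM |
| X | 10 mM | 10 mM | 10.0 mM |
| G | 40 µM | 80 µM | 40 µM |
| temperature | 100 °C | 100 °C | 100 °C |
| remark | the very flask that is asked about, followed so far | run made earlier |  |
| time |  |  | 30 h |

| run | time / h | Q / % | E / % |
|---|---|---|---|
| east | 1.33 | 8.9 | 80.7 |
| east | 4.00 | 18.7 | 63.7 |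
| east | 6.00 | 22.3 | 57.8 |
| east | 10.0 | 24.3 | 52.8 |
| east | 15.0 | 25.8 | 52.4 |
| east | 20.0 | 26.4 | 51.1 |
| north-east | 2.00 | 21.9 | 67.4 |
| north-east | 6.00 | 33.4 | 52.7 |
| north-east | 10.0 | 33.0 | 51.1 |
| north-east | 15.0 | 34.1 | 50.5 |
| north-east | 25.0 | 34.6 | 49.6 |
| north-east | 30.0 | 35.2 | 49.9 |

(standard deviation of a reading: 0.5 percentage points)

- removed Q is counted in
- the analysis behind the earlier runs scatters by 0.5 percentage points, standard deviation
- the earlier runs do not show what temperature does; that part of a forecast is a guess
- additions bring no volume worth counting

- green: change nothing and wait 10 h more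
- grey: at 30 h add X, 50.0% of the amount charged, then wait 10 h
- teal: at 30 h take out 90% of the Q then present, then wait 10 h
- violet: at 30 h raise the temperature by 10 K, then wait 10 h
- amber: at 30 h add G, 100% of the amount charged, then wait 10 h

- Q, in percent of the E first charged, at 30 h
- what to do for the largest gain in Q; "none" if nothing gains more than 2 percentage points (green / grey / teal / violet / amber / none)
- Q present, with what was taken out counted in, in percent of the E first charged, after violet
- Q present, with what was taken out counted in, in percent of the E first charged, after amber

In the east flask, the reading at 20.0 h gives Q over E lost as 54.0%. With one E lost per X spent, that ratio is Q per X spent. If the whole charge of X is spent by 30 h, Q stands at 27.0% of the E charged.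

The weak link is that single reading, which scatters by 0.5 percentage points. So we reforge it and pool the east readings from 10.0 h on, which gives 53.2%. This is the X-yield, Q made per X spent in the east flask, and it is a reading with scatter. We commit to 26.6%.

Grey adds 5.00 mM of X. If that is spent within 10 h, the X-yield gives 13 points.

The forecast says 26.8% (26.2% to 27.5%), where we say 26.6%, and 26.9% after violet and 26.9% after amber. It picks grey for about 10 points, where our count gives 13 points, and holds that “With no X left, waiting, removing Q, heating, or adding G gain almost nothing”.

The flask gives 26.6% at 30 h, 26.6% after violet and 26.6% after amber. The best choice is grey, which gains 13 points.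

    E + X + G → Q + G, rate k1*[E]*[X]*[G]/(1 + ([E]/sat1)) (15.0 mM, k = 9600 M⁻² min⁻¹, Ea = 49.0 kJ mol⁻¹)
    E + X → L (k = 0.170 M⁻¹ min⁻¹, Ea = 79.0 kJ mol⁻¹)
    (constants at 100 °C)

In a neighbour flask charged with [X] = 25 mM, E falls to 0.19% by 30.0 h. The X-yield read in the east flask counts 53.2% of the E lost as Q, and that neighbour holds 58.0%, more than this count. In the asked flask, 0.0430% of the charged X stands at 30.0 h. Multiplied by the X-yield, this leaves 0.011 points of Q to come, and green gains 0.011 points. At 300 h the flask holds E 50.0%, X 0% and Q 26.6%.

The numbers in the tables are calculated with made-up constants; scatter was added.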